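**Plan**
- Last cuts: the two ester C–O bonds, the benzylic C–H (from an acetyl group) and the aldehyde oxidation level (from CH2OSi). This leaves a 5-acetyl-3-hydroxy-2-alkenyl-2,3-dihydrobenzofuran.
- Main cut: both bonds to C2 of the dihydrofuran (C2–C3 and O1–C2). C3, C3a, C7a and O1 are the formyl carbon, two ring carbons and phenol oxygen of 5-acetylsalicylaldehyde; C2 with its propenyl arm is the CH2 of a 2-(silyloxymethyl)allyl bromide.
- Enabling feature: C2 is both bound to O1 and allylic to the 1,1-disubstituted alkene, next to the benzylic carbinol C3 that sits ortho to O1. This allylic carbon can act first as a nucleophile (sulfonium ylide, towards the aldehyde) and then as an electrophile (vinyl oxirane, towards the ortho phenoxide), i.e. as a one-carbon 1,1-dipole.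
- Forward: bromide plus a C2-symmetric chiral thiolane gives a sulfonium salt; a [4+1] ylide annulation closes the only ring that has to be made; then isovalerate, ketone reduction, (R)-2-methylbutanoate, desilylation and oxidation to the enal.
- Stereochemistry: C2 and C3 from the (2R,5R)-2,5-dimethylthiolane auxiliary (absolute) and the trans-oxirane/anti-opening sequence (relative, 2,3-trans); the benzylic carbinol from (R,R)-TsDPEN–Ru transfer hydrogenation; the acyl α-centre from purchased (R)-2-methylbutanoic acid.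

Key step: step 6

Remark: the sense of induction of the thiolanium allylide is assumed to follow that of benzylidene transfer with the same sulfide; if it proved opposite, the (2S,5S)-sulfide from (2R,5R)-hexane-2,5-diol would be used in the same way.

**Route**

Step 1
Reactants: 1 2-methylidenepropane-1,3-diol
Product: 2 2-({[tert-butyl(dimethyl)silyl]oxy}methyl)prop-2-en-1-ol
Conditions: NaH (1.0 equiv), THF, 0 °C → rt; then TBSCl (1.0 equiv)
Reagents that add atoms: tert-butyldimethylsilyl chloride, C[Si](C)(Cl)C(C)(C)C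
Why: O-silylation of the monosodium alkoxide of a symmetric diol should stop after one silyl group because only one equivalent of alkoxide is formed; no stereocentre is involved.

Step 2
Reactants: 2 2-({[tert-butyl(dimethyl)silyl]oxy}methyl)prop-2-en-1-ol
Product: 3 {[2-(bromomethyl)prop-2-en-1-yl]oxy}(tert-butyl)dimethylsilane
Conditions: CBr4, PPh3, CH2Cl2, 0 °C
Reagents that add atoms: carbon tetrabromide, BrC(Br)(Br)Br
Why: Appel bromination of the primary allylic alcohol is neutral and should leave the silyl ether intact; SN2 and SN2' displacement give the same bromide because the 2-substituted allyl unit is symmetric.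

Step 3
Reactants: 4 (2S,5S)-hexane-2,5-diol
Product: 5 (2S,5S)-hexane-2,5-diyl dimethanesulfonate
Conditions: MsCl (2.4 equiv), Et3N (3 equiv), CH2Cl2, −20 → 0 °C
Reagents that add atoms: methanesulfonyl chloride, CS(=O)(=O)Cl
Why: Mesylation at oxygen does not touch the C–O bonds, so both stereocentres are retained.

Step 4
Reactants: 5 (2S,5S)-hexane-2,5-diyl dimethanesulfonate
Product: 6 (2R,5R)-2,5-dimethylthiolane
Conditions: Na2S·9H2O, DMSO, rt → 40 °C
Reagents that add atoms: sodium sulfide, [Na+].[Na+].[S-2]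
Why: Double SN2 displacement by sulfide (the second a 5-exo-tet closure) inverts both carbons and should give the C2-symmetric trans-thiolane; the stereocentres come from the purchased diol.

Step 5
Reactants: 3 {[2-(bromomethyl)prop-2-en-1-yl]oxy}(tert-butyl)dimethylsilane, 6 (2R,5R)-2,5-dimethylthiolane
Product: 7 (2R,5R)-1-[2-({[tert-butyl(dimethyl)silyl]oxy}methyl)prop-2-en-1-yl]-2,5-dimethylthiolan-1-ium tetrafluoroborate
Conditions: NaBF4 (5 equiv), CH2Cl2/H2O (1:1), rt
Reagents that add atoms: sodium tetrafluoroborate, [Na+].F[B-](F)(F)F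
Why: S-alkylation of the thioether by the reactive allylic bromide, driven by transfer of bromide to the aqueous phase, should give one sulfonium salt; the two lone pairs of the C2-symmetric sulfide are homotopic, so sulfur is not a stereocentre.

Step 6
Reactants: 7 (2R,5R)-1-[2-({[tert-butyl(dimethyl)silyl]oxy}methyl)prop-2-en-1-yl]-2,5-dimethylthiolan-1-ium tetrafluoroborate, 8 5-acetyl-2-hydroxybenzaldehyde
Product: 11 1-[(2R,3S)-2-(3-{[tert-butyl(dimethyl)silyl]oxy}prop-1-en-2-yl)-3-hydroxy-2,3-dihydro-1-benzofuran-5-yl]ethan-1-one, via sulfonium ylide 9 (not isolated), via vinyl oxirane 10 (not isolated)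
Conditions: NaOH (powdered, 2.2 equiv), t-BuOH/H2O (9:1), 0 °C → rt, then 45 °C; aq NH4Cl
Reagents that add atoms: none
Why: Hydroxide converts 8 into its phenoxide and 7 into allylic ylide 9, whose sulfur-bound carbon (future C2) adds to the formyl carbon (future C3) to give an anti-betaine; 3-exo-tet displacement of the sulfide gives trans-vinyl oxirane 10, which the ortho phenoxide opens at the allylic carbon by anti SN2 attack (a 5-endo oxirane opening; the 4-exo mode at the benzylic carbon is geometrically excluded) to form the O1–C2 bond. The closest known reactions are the asymmetric Corey–Chaykovsky synthesis of vinyl oxiranes from chiral thiolanium allylides and aldehydes, and the sulfur-ylide annulation of salicylaldehydes to 2,3-dihydrobenzofuran-3-ols. C2 is reagent-controlled: in the ylide of the (2R,5R)-thiolane the allyl substituent should lie syn to the sulfur lone pair and the ring methyl group cis to the ylide carbon should shield one face, which corresponds to the (S,S)-oxirane series in benzylidene transfer; this sets the oxirane carbon as S, and inversion in the ring closure makes C2 R. C3 follows from the anti-betaine (trans-oxirane) preference of semi-stabilised ylides with aryl aldehydes and is not touched by the cyclisation, so the stereospecific opening should give only the 2,3-trans ring. The step needs formyl over acetyl selectivity (secured by the higher reactivity of the aldehyde, with the phenoxide deactivating the ketone and its enolisation), α- over γ-attack of the allylide, and attack of the phenoxide at C2 rather than at the terminal CH2, which is secured by ring size (five versus seven).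

Step 7
Reactants: 11 1-[(2R,3S)-2-(3-{[tert-butyl(dimethyl)silyl]oxy}prop-1-en-2-yl)-3-hydroxy-2,3-dihydro-1-benzofuran-5-yl]ethan-1-one
Product: 12 (2R,3S)-5-acetyl-2-(3-{[tert-butyl(dimethyl)silyl]oxy}prop-1-en-2-yl)-2,3-dihydro-1-benzofuran-3-yl 3-methylbutanoate
Conditions: (i-PrCH2CO)2O (1.5 equiv), Et3N, DMAP (0.1 equiv), CH2Cl2, 0 °C → rt
Reagents that add atoms: 3-methylbutanoic anhydride, CC(C)CC(=O)OC(=O)CC(C)C
Why: DMAP-catalysed acyl transfer to the secondary benzylic alcohol occurs at oxygen, so C3 is retained; the para acetyl group disfavours ionisation of the C3–O bond.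

Step 8
Reactants: 12 (2R,3S)-5-acetyl-2-(3-{[tert-butyl(dimethyl)silyl]oxy}prop-1-en-2-yl)-2,3-dihydro-1-benzofuran-3-yl 3-methylbutanoate
Product: 13 (2R,3S)-2-(3-{[tert-butyl(dimethyl)silyl]oxy}prop-1-en-2-yl)-5-[(1R)-1-hydroxyethyl]-2,3-dihydro-1-benzofuran-3-yl 3-methylbutanoate
Conditions: RuCl[(R,R)-TsDPEN](p-cymene) (2 mol %), HCO2H/Et3N (5:2), CH2Cl2, 30 °C
Reagents that add atoms: none
Why: Noyori–Ikariya asymmetric transfer hydrogenation of the aryl methyl ketone; the (R,R)-catalyst should deliver hydride to the Si face through the CH/π-organised six-membered transition state, as with acetophenone, setting the (R)-carbinol and leaving ester, alkene and silyl ether untouched.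

Step 9
Reactants: 13 (2R,3S)-2-(3-{[tert-butyl(dimethyl)silyl]oxy}prop-1-en-2-yl)-5-[(1R)-1-hydroxyethyl]-2,3-dihydro-1-benzofuran-3-yl 3-methylbutanoate, 14 (2R)-2-methylbutanoic acid
Product: 15 (1R)-1-[(2R,3S)-2-(3-{[tert-butyl(dimethyl)silyl]oxy}prop-1-en-2-yl)-3-[(3-methylbutanoyl)oxy]-2,3-dihydro-1-benzofuran-5-yl]ethyl (2R)-2-methylbutanoate
Conditions: DCC (1.3 equiv), DMAP (0.1 equiv), CH2Cl2, 0 °C → rt
Reagents that add atoms: none
Why: Steglich esterification acylates the alcohol at oxygen, so the carbinol centre is retained; the α-centre of the simple α-branched acid should not enolise under carbodiimide activation at 0 °C with catalytic DMAP.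

Step 10
Reactants: 15 (1R)-1-[(2R,3S)-2-(3-{[tert-butyl(dimethyl)silyl]oxy}prop-1-en-2-yl)-3-[(3-methylbutanoyl)oxy]-2,3-dihydro-1-benzofuran-5-yl]ethyl (2R)-2-methylbutanoate
Product: 16 (1R)-1-[(2R,3S)-2-(3-hydroxyprop-1-en-2-yl)-3-[(3-methylbutanoyl)oxy]-2,3-dihydro-1-benzofuran-5-yl]ethyl (2R)-2-methylbutanoate
Conditions: TBAF (1.5 equiv), AcOH (1.5 equiv), THF, 0 °C → rt
Reagents that add atoms: none
Why: Fluoride cleavage of the primary silyl ether, buffered with acetic acid so that the alkoxide is protonated at once, should leave both secondary esters and all four stereocentres unchanged.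

Step 11
Reactants: 16 (1R)-1-[(2R,3S)-2-(3-hydroxyprop-1-en-2-yl)-3-[(3-methylbutanoyl)oxy]-2,3-dihydro-1-benzofuran-5-yl]ethyl (2R)-2-methylbutanoate
Product: 17 (1R)-1-[(2R,3S)-3-[(3-methylbutanoyl)oxy]-2-(3-oxoprop-1-en-2-yl)-2,3-dihydro-1-benzofuran-5-yl]ethyl (2R)-2-methylbutanoate
Conditions: activated MnO2 (excess), CH2Cl2, rt
Reagents that add atoms: none
Why: Heterogeneous MnO2 oxidation is selective for the allylic alcohol and should give the 2-substituted acrolein under neutral, non-nucleophilic conditions that neither open the ring by SN2' addition nor ionise the benzylic esters.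

**Compound list**
1 | 2-methylidenepropane-1,3-diol | C=C(CO)CO | starting material
2 | 2-({[tert-butyl(dimethyl)silyl]oxy}methyl)prop-2-en-1-ol | C=C(CO)CO[Si](C)(C)C(C)(C)C | intermediate
3 | {[2-(bromomethyl)prop-2-en-1-yl]oxy}(tert-butyl)dimethylsilane | C=C(CBr)CO[Si](C)(C)C(C)(C)C | intermediate
4 | (2S,5S)-hexane-2,5-diol | C[C@H](O)CC[C@H](C)O | starting material
5 | (2S,5S)-hexane-2,5-diyl dimethanesulfonate | C[C@H](OS(C)(=O)=O)CC[C@H](C)OS(C)(=O)=O | intermediate
6 | (2R,5R)-2,5-dimethylthiolane | C[C@@H]1CC[C@@H](C)S1 | intermediate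
7 | (2R,5R)-1-[2-({[tert-butyl(dimethyl)silyl]oxy}methyl)prop-2-en-1-yl]-2,5-dimethylthiolan-1-ium tetrafluoroborate | C[C@@H]1CC[C@@H](C)[S+]1CC(=C)CO[Si](C)(C)C(C)(C)C.F[B-](F)(F)F | intermediate
8 | 5-acetyl-2-hydroxybenzaldehyde | CC(=O)c1ccc(O)c(C=O)c1 | starting material
9 | allylic sulfonium ylide derived from 7 | C[C@@H]1CC[C@@H](C)[S+]1[CH-]C(=C)CO[Si](C)(C)C(C)(C)C | intermediate
10 | 1-{3-[(2S,3S)-3-(3-{[tert-butyl(dimethyl)silyl]oxy}prop-1-en-2-yl)oxiran-2-yl]-4-hydroxyphenyl}ethan-1-one (present as its sodium phenoxide) | C=C(CO[Si](C)(C)C(C)(C)C)[C@@H]1O[C@H]1c2cc(C(C)=O)ccc2O | intermediate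
11 | 1-[(2R,3S)-2-(3-{[tert-butyl(dimethyl)silyl]oxy}prop-1-en-2-yl)-3-hydroxy-2,3-dihydro-1-benzofuran-5-yl]ethan-1-one | C=C(CO[Si](C)(C)C(C)(C)C)[C@H]1Oc2ccc(C(C)=O)cc2[C@@H]1O | intermediate
12 | (2R,3S)-5-acetyl-2-(3-{[tert-butyl(dimethyl)silyl]oxy}prop-1-en-2-yl)-2,3-dihydro-1-benzofuran-3-yl 3-methylbutanoate | C=C(CO[Si](C)(C)C(C)(C)C)[C@H]1Oc2ccc(C(C)=O)cc2[C@@H]1OC(=O)CC(C)C | intermediate
13 | (2R,3S)-2-(3-{[tert-butyl(dimethyl)silyl]oxy}prop-1-en-2-yl)-5-[(1R)-1-hydroxyethyl]-2,3-dihydro-1-benzofuran-3-yl 3-methylbutanoate | C=C(CO[Si](C)(C)C(C)(C)C)[C@H]1Oc2ccc([C@@H](C)O)cc2[C@@H]1OC(=O)CC(C)C | intermediate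
14 | (2R)-2-methylbutanoic acid | CC[C@@H](C)C(=O)O | starting material
15 | (1R)-1-[(2R,3S)-2-(3-{[tert-butyl(dimethyl)silyl]oxy}prop-1-en-2-yl)-3-[(3-methylbutanoyl)oxy]-2,3-dihydro-1-benzofuran-5-yl]ethyl (2R)-2-methylbutanoate | C=C(CO[Si](C)(C)C(C)(C)C)[C@H]1Oc2ccc([C@@H](C)OC(=O)[C@H](C)CC)cc2[C@@H]1OC(=O)CC(C)C | intermediate
16 | (1R)-1-[(2R,3S)-2-(3-hydroxyprop-1-en-2-yl)-3-[(3-methylbutanoyl)oxy]-2,3-dihydro-1-benzofuran-5-yl]ethyl (2R)-2-methylbutanoate | C=C(CO)[C@H]1Oc2ccc([C@@H](C)OC(=O)[C@H](C)CC)cc2[C@@H]1OC(=O)CC(C)C | intermediate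
17 | (1R)-1-[(2R,3S)-3-[(3-methylbutanoyl)oxy]-2-(3-oxoprop-1-en-2-yl)-2,3-dihydro-1-benzofuran-5-yl]ethyl (2R)-2-methylbutanoate | C=C(C=O)[C@H]1Oc2ccc([C@@H](C)OC(=O)[C@H](C)CC)cc2[C@@H]1OC(=O)CC(C)C | target

**Step count**
Total: 11 steps. Longest linear sequence: 9 steps (steps 1, 2, 5, 6, 7, 8, 9, 10, 11; the branch through steps 3 and 4 is equally long).

**Steps most likely to fail**

1. Step 6. What may go wrong: O-allylation of the phenoxide by the sulfonium salt instead of ylide addition; attack of the ylide on the acetyl group or aldol condensation between acetyl and formyl groups; slow or non-stereospecific opening of the oxirane; insufficient facial selectivity of the ylide. The fallback sets out from 3 and 8 and returns at 11. Bromide 3 and PPh3 (MeCN, 60 °C) would give the allylic phosphonium bromide F1. Its ylide (NaHMDS, one equivalent each for the phenol and for F1, THF, −78 °C → rt) with 8, followed by iodine-catalysed isomerisation, would give the (E)-dienyl phenol F2. Ac2O/pyridine would give the aryl acetate F3. Shi epoxidation with the enantiomeric (L-fructose-derived) ketone catalyst, which prefers the trans-disubstituted over the 1,1-disubstituted alkene, would give the (2S,3S)-oxirane F4. K2CO3/MeOH would then remove the acetate, and the phenoxide would close the ring to 11.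

2. Step 8. What may go wrong: slow hydride transfer to the electron-rich ketone, poor facial selectivity, or acid-induced ionisation of a benzylic C–O bond. The fallback sets out from 12 and returns at 13 and 15. NaBH4 (MeOH/THF, −20 °C) would reduce the ketone without facial control to 13 and its (1S)-epimer F5. Immobilised Candida antarctica lipase B with vinyl acetate should acetylate only the (1R)-carbinol, giving the acetate F6, from which unreacted F5 is easily separated. F5 would be coupled with 14 under Mitsunobu conditions (PPh3, DIAD, toluene, 0 °C), with inversion, to give 15. F6 would be hydrolysed by the same lipase in phosphate buffer back to 13, which re-enters at step 9.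

3. Step 10. What may go wrong: migration or loss of an acyl group, or ionisation of the p-alkoxybenzylic ester, during silyl cleavage. The fallback sets out from 13 and returns at 17. The silyl ether would be cleaved before the labile benzylic ester exists (TBAF/AcOH, THF) to give the diol F7. TEMPO/PhI(OAc)2 should oxidise the primary allylic alcohol in preference to the secondary benzylic one to give the hydroxy enal F8. Esterification with 14 (DCC, catalytic DMAP, −20 °C) would give 17 directly.

**Further compounds**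
F1 | step 6 | [2-({[tert-butyl(dimethyl)silyl]oxy}methyl)prop-2-en-1-yl](triphenyl)phosphonium bromide | C=C(C[P+](c1ccccc1)(c1ccccc1)c1ccccc1)CO[Si](C)(C)C(C)(C)C.[Br-]
F2 | step 6 | 1-{3-[(1E)-3-({[tert-butyl(dimethyl)silyl]oxy}methyl)buta-1,3-dien-1-yl]-4-hydroxyphenyl}ethan-1-one | C=C(CO[Si](C)(C)C(C)(C)C)/C=C/c1cc(C(C)=O)ccc1O
F3 | step 6 | 4-acetyl-2-[(1E)-3-({[tert-butyl(dimethyl)silyl]oxy}methyl)buta-1,3-dien-1-yl]phenyl acetate | C=C(CO[Si](C)(C)C(C)(C)C)/C=C/c1cc(C(C)=O)ccc1OC(C)=O
F4 | step 6 | 4-acetyl-2-[(2S,3S)-3-(3-{[tert-butyl(dimethyl)silyl]oxy}prop-1-en-2-yl)oxiran-2-yl]phenyl acetate | C=C(CO[Si](C)(C)C(C)(C)C)[C@@H]1O[C@H]1c2cc(C(C)=O)ccc2OC(C)=O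
F5 | step 8 | (2R,3S)-2-(3-{[tert-butyl(dimethyl)silyl]oxy}prop-1-en-2-yl)-5-[(1S)-1-hydroxyethyl]-2,3-dihydro-1-benzofuran-3-yl 3-methylbutanoate | C=C(CO[Si](C)(C)C(C)(C)C)[C@H]1Oc2ccc([C@H](C)O)cc2[C@@H]1OC(=O)CC(C)C
F6 | step 8 | (2R,3S)-5-[(1R)-1-(acetyloxy)ethyl]-2-(3-{[tert-butyl(dimethyl)silyl]oxy}prop-1-en-2-yl)-2,3-dihydro-1-benzofuran-3-yl 3-methylbutanoate | C=C(CO[Si](C)(C)C(C)(C)C)[C@H]1Oc2ccc([C@@H](C)OC(C)=O)cc2[C@@H]1OC(=O)CC(C)C
F7 | step 10 | (2R,3S)-5-[(1R)-1-hydroxyethyl]-2-(3-hydroxyprop-1-en-2-yl)-2,3-dihydro-1-benzofuran-3-yl 3-methylbutanoate | C=C(CO)[C@H]1Oc2ccc([C@@H](C)O)cc2[C@@H]1OC(=O)CC(C)C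
F8 | step 10 | (2R,3S)-5-[(1R)-1-hydroxyethyl]-2-(3-oxoprop-1-en-2-yl)-2,3-dihydro-1-benzofuran-3-yl 3-methylbutanoate | C=C(C=O)[C@H]1Oc2ccc([C@@H](C)O)cc2[C@@H]1OC(=O)CC(C)C
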